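The target is numbered as 6H-isochromene. Its pyran ring (O2, C1, C8a, C4a, C4, C3) is a vinylogous 4-pyranone fused through C4a–C8a to the cyclohexenone ring. C4a is the β-carbon and C4 the γ-carbon of the C6 enone, and C8a is α to a C1 formyl group. The key step uses this. An open-chain aldehyde–ynone, carrying the C7/C8 diol as an acetonide, closes the carbocycle by Michael addition (C8a to C4a). Its bis-silyl trienol ether is acylated at C4 by a fumaroyl chloride (C3), and acid closes the pyran, all in one flask. The diol comes from 2-C-methyl-D-erythrono-1,4-lactone; the orsellinate is attached last.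

Key step: step 8

Remark: 2-C-methyl-D-erythrono-1,4-lactone, (3R,4R), is taken as a purchasable chiral-pool compound; its two stereocentres become C7 and C8 and no bond to them is broken in the route.

Step 1
Reactants: 1 2-C-methyl-D-erythrono-1,4-lactone
Product: 2 (3aR,6aR)-2,2,3a-trimethyltetrahydrofuro[3,4-d][1,3]dioxol-4-one (cis-fused acetonide of 1)
Conditions: Me2C(OMe)2, TsOH·H2O (cat.), acetone, 23 °C
Reagents that add atoms: 2,2-dimethoxypropane, COC(C)(C)OC
Why: Acid-catalysed transketalisation (acetonide formation) is favoured for the cis-1,2-diol on the five-membered lactone and touches neither stereocentre.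

Step 2
Reactants: 2 acetonide lactone
Product: 3 (4R,5R)-5-(hydroxymethyl)-N-methoxy-N,2,2,4-tetramethyl-1,3-dioxolane-4-carboxamide
Conditions: MeNH(OMe)·HCl, i-PrMgCl, THF, −20 → 0 °C
Reagents that add atoms: N,O-dimethylhydroxylamine hydrochloride, CNOC.Cl
Why: The chloromagnesium amide opens the lactone by acyl substitution (Weinreb amide formation), and the hydroxy amide is taken on crude so that it cannot relactonise.

Step 3
Reactants: 3 hydroxy Weinreb amide
Product: 4 (4R,5S)-5-formyl-N-methoxy-N,2,2,4-tetramethyl-1,3-dioxolane-4-carboxamide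
Conditions: Dess–Martin periodinane, CH2Cl2, 0 → 23 °C
Reagents that add atoms: none
Why: Dess–Martin oxidation converts the primary alcohol into the aldehyde under non-basic conditions that should leave the adjacent dioxolane stereocentre (later C8) intact.

Step 4
Reactants: 4 aldehyde
Product: 5 (4R,5R)-N-methoxy-5-(2-methoxyethenyl)-N,2,2,4-tetramethyl-1,3-dioxolane-4-carboxamide (E/Z mixture)
Conditions: MeOCH2PPh3Cl, KN(SiMe3)2, THF, 0 °C; then 4, −78 → 0 °C
Reagents that add atoms: (methoxymethyl)triphenylphosphonium chloride, COC[P+](c1ccccc1)(c1ccccc1)c1ccccc1.[Cl-]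
Why: Wittig methoxymethylenation (first half of a one-carbon homologation) should take place at the aldehyde and not at the hindered quaternary Weinreb amide, and the low temperature limits enolisation of the α-alkoxy aldehyde; the enol ether geometry is irrelevant.

Step 5
Reactants: 5 enol ether Weinreb amide
Product: 6 1-[(4R,5R)-5-(2-methoxyethenyl)-2,2,4-trimethyl-1,3-dioxolan-4-yl]but-2-yn-1-one (E/Z mixture)
Conditions: MeC≡CMgBr, THF, 0 → 23 °C
Reagents that add atoms: prop-1-yn-1-ylmagnesium bromide, CC#C[Mg]Br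
Why: In this Weinreb ketone synthesis the chelated tetrahedral intermediate survives until work-up, so the alkynyl Grignard reagent adds once and the ynone results.

Step 6
Reactants: 6 enol ether ynone
Product: 7 2-[(4R,5R)-5-(but-2-ynoyl)-2,2,5-trimethyl-1,3-dioxolan-4-yl]acetaldehyde
Conditions: TsOH·H2O (cat.), acetone–H2O (20:1), 0 → 23 °C
Reagents that add atoms: water, O
Why: Acid-catalysed enol ether hydrolysis completes the homologation, acetone as solvent holds the acetonide in place, and the sensitive keto aldehyde is used at once.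

Step 7
Reactants: 8 (2E)-4-tert-butoxy-4-oxobut-2-enoic acid (mono-tert-butyl fumarate)
Product: 9 tert-butyl (2E)-4-chloro-4-oxobut-2-enoate
Conditions: (COCl)2, DMF (cat.), CH2Cl2, 0 → 23 °C
Reagents that add atoms: oxalyl chloride, ClC(=O)C(=O)Cl
Why: Vilsmeier-type activation with oxalyl chloride and catalytic DMF gives the acid chloride with only volatile by-products, and the E-alkene and tert-butyl ester should survive at this temperature.

Step 8
Reactants: 7 keto aldehyde; 9 tert-butyl (2E)-4-chloro-4-oxobut-2-enoate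
Product: 13 tert-butyl (2E)-3-[(7R,8R)-7-methyl-6-oxo-7,8-(propane-2,2-diyldioxy)-7,8-dihydro-6H-isochromen-3-yl]prop-2-enoate, via hydroxymethylene enone 10 (not isolated), via bis-silyl trienol ether 11 (not isolated), via acylated hydroxymethylene enone 12 (not isolated)
Conditions: DBU (1.05 equiv), CH2Cl2, −20 → 0 °C; then Me3SiOTf (2.5 equiv), Et3N (3 equiv), −78 → 0 °C; then 9 (1.2 equiv), −78 → 0 °C; then AcOH–H2O, 23 → 40 °C (one flask)
Reagents that add atoms: none
Why: DBU enolises the aldehyde and C8a adds to the ynone β-carbon C4a (intramolecular Michael addition, 6-endo-dig), which closes the carbocycle, and prototropy gives the stabilised hydroxymethylene enone 10. Me3SiOTf/Et3N silylates O2 and O6 and removes a proton from the C4 methyl group (soft enolisation) to give the cross-conjugated trienol ether 11, a vinylogous 1,3-bis(silyloxy)-1,3-diene. Such dienes are acylated by acid chlorides at their terminal carbon, the known entry to 3,5-dioxo compounds and 4-pyranones, and 11 should likewise be acylated by 9 at C4 (its γ-position in both silyl dienol ether arms), which forms C3–C4. Aqueous acid removes the silyl groups, and O2 of 12 adds to the C3 ketone (6-exo-trig) with loss of water, which closes the pyran as a vinylogous 4-pyranone. No stereocentre is formed; C7 is quaternary and C8–H is not acidic in 10 to 13, so the lactone-derived configuration is carried through. The step needs C-attack at C4a to outrun β-elimination of the C8 acetal oxygen (the tether, the electrophilic ynone and the low temperature favour it), and it needs 1,2-acylation at C4 (the acid chloride carbonyl is more electrophilic than the fumarate alkene); only O2 can close a ring without a bridgehead alkene.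

Step 9
Reactants: 13 acetonide
Product: 14 tert-butyl (2E)-3-[(7R,8R)-7,8-dihydroxy-7-methyl-6-oxo-7,8-dihydro-6H-isochromen-3-yl]prop-2-enoate
Conditions: AcOH–H2O (4:1), 60 °C
Reagents that add atoms: none
Why: Mild aqueous acid hydrolyses the isopropylidene acetal, while the tert-butyl ester and the vinylogous pyranone (itself formed under acid) should be stable.

Step 10
Reactants: 15 methyl 2,4-dihydroxy-6-methylbenzoate (methyl orsellinate)
Product: 16 methyl 2,4-bis(methoxymethoxy)-6-methylbenzoate
Conditions: MOMCl, NaH, DMF, 0 → 23 °C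
Reagents that add atoms: chloromethyl methyl ether, COCCl
Why: Williamson-type O-alkylation of both phenoxides works once NaH has broken the hydrogen bond of the ortho hydroxyl to the ester.

Step 11
Reactants: 16 bis-MOM methyl ester
Product: 17 2,4-bis(methoxymethoxy)-6-methylbenzoic acid
Conditions: KOH, MeOH–H2O (3:1), 80 °C; then 1 M HCl, 0 °C, to pH 4
Reagents that add atoms: potassium hydroxide, [K+].[OH-]
Why: Saponification of the hindered 2,6-disubstituted benzoate needs hot hydroxide, which the MOM acetals tolerate, and the cold, brief acidification keeps them intact.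

Step 12
Reactants: 14 diol; 17 2,4-bis(methoxymethoxy)-6-methylbenzoic acid
Product: 19 (7R,8R)-3-[(1E)-3-tert-butoxy-3-oxoprop-1-en-1-yl]-7-hydroxy-7-methyl-6-oxo-7,8-dihydro-6H-isochromen-8-yl 2,4-bis(methoxymethoxy)-6-methylbenzoate, via acid chloride 18 (not isolated)
Conditions: 17, Me2C=C(Cl)NMe2, CH2Cl2, 0 → 23 °C; then 14, pyridine, DMAP (cat.), 0 → 23 °C
Reagents that add atoms: none
Why: Esterification through the acid chloride, made under neutral conditions with the α-chloroenamine so that the MOM groups survive, should occur at the secondary allylic C8 hydroxyl because the tertiary, hydrogen-bonded C7 hydroxyl is far more hindered, and C8 keeps its configuration since only its O–H bond reacts.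

Step 13
Reactants: 19 protected ester
Product: 20 (2E)-3-[(7R,8R)-8-(2,4-dihydroxy-6-methylbenzoyloxy)-7-hydroxy-7-methyl-6-oxo-7,8-dihydro-6H-isochromen-3-yl]prop-2-enoic acid
Conditions: CF3CO2H–CH2Cl2 (1:4), H2O (5 equiv), 0 → 23 °C
Reagents that add atoms: none
Why: Acidolysis cleaves the tert-butyl ester (loss of 2-methylpropene) and both MOM acetals in one operation, and the C8 ester should not ionise because C8 lies β to the C6 ketone and next to the oxygenated C7.

Compound list
1 | 2-C-methyl-D-erythrono-1,4-lactone, (3R,4R)-3,4-dihydroxy-3-methyloxolan-2-one | C[C@@]1(O)[C@H](O)COC1=O | starting material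
2 | (3aR,6aR)-2,2,3a-trimethyltetrahydrofuro[3,4-d][1,3]dioxol-4-one | C[C@@]12OC(C)(C)O[C@@H]1COC2=O | intermediate
3 | (4R,5R)-5-(hydroxymethyl)-N-methoxy-N,2,2,4-tetramethyl-1,3-dioxolane-4-carboxamide | CON(C)C(=O)[C@]1(C)OC(C)(C)O[C@@H]1CO | intermediate
4 | (4R,5S)-5-formyl-N-methoxy-N,2,2,4-tetramethyl-1,3-dioxolane-4-carboxamide | CON(C)C(=O)[C@]1(C)OC(C)(C)O[C@@H]1C=O | intermediate
5 | (4R,5R)-N-methoxy-5-(2-methoxyethenyl)-N,2,2,4-tetramethyl-1,3-dioxolane-4-carboxamide (E/Z mixture) | CON(C)C(=O)[C@]1(C)OC(C)(C)O[C@@H]1C=COC | intermediate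
6 | 1-[(4R,5R)-5-(2-methoxyethenyl)-2,2,4-trimethyl-1,3-dioxolan-4-yl]but-2-yn-1-one (E/Z mixture) | CC#CC(=O)[C@]1(C)OC(C)(C)O[C@@H]1C=COC | intermediate
7 | 2-[(4R,5R)-5-(but-2-ynoyl)-2,2,5-trimethyl-1,3-dioxolan-4-yl]acetaldehyde | CC#CC(=O)[C@]1(C)OC(C)(C)O[C@@H]1CC=O | intermediate
8 | (2E)-4-tert-butoxy-4-oxobut-2-enoic acid | CC(C)(C)OC(=O)/C=C/C(=O)O | starting material
9 | tert-butyl (2E)-4-chloro-4-oxobut-2-enoate | CC(C)(C)OC(=O)/C=C/C(=O)Cl | intermediate
10 | (3aR,7aR)-7-(hydroxymethylidene)-2,2,3a,6-tetramethyl-7,7a-dihydro-1,3-benzodioxol-4(3aH)-one | CC1=CC(=O)[C@]2(C)OC(C)(C)O[C@@H]2C1=CO | intermediate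
11 | (3aR,7aR)-2,2,3a-trimethyl-6-methylidene-4-(trimethylsilyloxy)-7-[(trimethylsilyloxy)methylidene]-3a,6,7,7a-tetrahydro-1,3-benzodioxole | C=C1C=C(O[Si](C)(C)C)[C@]2(C)OC(C)(C)O[C@@H]2C1=CO[Si](C)(C)C | intermediate
12 | tert-butyl (2E)-5-[(3aR,7aR)-7-(hydroxymethylidene)-2,2,3a-trimethyl-4-oxo-3a,4,7,7a-tetrahydro-1,3-benzodioxol-6-yl]-4-oxopent-2-enoate | CC(C)(C)OC(=O)/C=C/C(=O)CC1=CC(=O)[C@]2(C)OC(C)(C)O[C@@H]2C1=CO | intermediate
13 | tert-butyl (2E)-3-[(7R,8R)-7-methyl-6-oxo-7,8-(propane-2,2-diyldioxy)-7,8-dihydro-6H-isochromen-3-yl]prop-2-enoate | CC(C)(C)OC(=O)/C=C/C1=CC2=CC(=O)[C@]3(C)OC(C)(C)O[C@@H]3C2=CO1 | intermediate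
14 | tert-butyl (2E)-3-[(7R,8R)-7,8-dihydroxy-7-methyl-6-oxo-7,8-dihydro-6H-isochromen-3-yl]prop-2-enoate | CC(C)(C)OC(=O)/C=C/C1=CC2=CC(=O)[C@](C)(O)[C@H](O)C2=CO1 | intermediate
15 | methyl 2,4-dihydroxy-6-methylbenzoate | COC(=O)c1c(C)cc(O)cc1O | starting material
16 | methyl 2,4-bis(methoxymethoxy)-6-methylbenzoate | COCOc1cc(C)c(C(=O)OC)c(OCOC)c1 | intermediate
17 | 2,4-bis(methoxymethoxy)-6-methylbenzoic acid | COCOc1cc(C)c(C(=O)O)c(OCOC)c1 | intermediate
18 | 2,4-bis(methoxymethoxy)-6-methylbenzoyl chloride | COCOc1cc(C)c(C(=O)Cl)c(OCOC)c1 | intermediate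
19 | (7R,8R)-3-[(1E)-3-tert-butoxy-3-oxoprop-1-en-1-yl]-7-hydroxy-7-methyl-6-oxo-7,8-dihydro-6H-isochromen-8-yl 2,4-bis(methoxymethoxy)-6-methylbenzoate | COCOc1cc(C)c(C(=O)O[C@@H]2C3=COC(/C=C/C(=O)OC(C)(C)C)=CC3=CC(=O)[C@]2(C)O)c(OCOC)c1 | intermediate
20 | (2E)-3-[(7R,8R)-8-(2,4-dihydroxy-6-methylbenzoyloxy)-7-hydroxy-7-methyl-6-oxo-7,8-dihydro-6H-isochromen-3-yl]prop-2-enoic acid | Cc1cc(O)cc(O)c1C(=O)O[C@@H]1C2=COC(/C=C/C(=O)O)=CC2=CC(=O)[C@]1(C)O | target

Total step count: 13
Longest linear sequence: 10 steps (steps 1 to 6, 8, 9, 12 and 13)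

Steps most likely to fail

1. Step 8. The aldehyde enolate may lose the C8 acetal oxygen by β-elimination before it closes the ring. The second silylation may stay incomplete, or Me3SiOTf may open the acetonide. The trienol ether may be acylated at oxygen, or may add to the fumarate alkene instead of being acylated at C4. Fallback, from 7 back to 13: pyrrolidine (1.1 equiv, CH2Cl2, 0 °C) is expected to convert 7, through its enamine and an intramolecular Stork-type conjugate addition to the ynone, into the isolable pyrrolidine dienaminone F1, with no free enolate involved. LiN(i-Pr)2 (2.5 equiv, THF, −78 °C) then removes a proton from the C4 methyl group, and acylation of the anion by 9 gives the acylated dienaminone F2; this is the known acylation of enaminones that leads to 4-pyranones. Aqueous AcOH closes the pyran with loss of pyrrolidine and gives 13.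

2. Step 12. The doubly ortho-substituted acid chloride may acylate the hindered C8 hydroxyl too slowly. The acyl group may go to, or migrate to, the C7 hydroxyl. The vinylogous pyranone may degrade on long exposure to the amine bases. Fallback, from 14 back to 19: Bu2Sn(OMe)2 (toluene, 23 °C, then evaporation) converts the cis-diol into the dibutylstannylene acetal F3. This is treated with acid chloride 18 (made as in step 12) in CH2Cl2 without amine base. Tin activates the less hindered secondary oxygen O8, and aqueous work-up gives 19.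

3. Step 4. The basic ylide may enolise the α-alkoxy aldehyde, which would scramble the stereocentre that becomes C8, or it may attack the Weinreb amide. Fallback, from 4 back to 7: non-basic Takai–Lombardo methylenation (Zn, CH2Br2, TiCl4, THF–CH2Cl2, 0 °C) gives the vinyl dioxolane amide F4. Hydroboration–oxidation (9-BBN, THF; then NaBO3·4H2O) gives the primary alcohol F5. MeC≡CMgBr (2.5 equiv, THF) converts the Weinreb amide into the hydroxy ynone F6, and Dess–Martin oxidation of the primary alcohol gives 7.

Further compounds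
F1 | step 8 | (3aR,7aR)-2,2,3a,6-tetramethyl-7-(pyrrolidin-1-ylmethylidene)-7,7a-dihydro-1,3-benzodioxol-4(3aH)-one | CC1=CC(=O)[C@]2(C)OC(C)(C)O[C@@H]2C1=CN1CCCC1
F2 | step 8 | tert-butyl (2E)-4-oxo-5-[(3aR,7aR)-2,2,3a-trimethyl-4-oxo-7-(pyrrolidin-1-ylmethylidene)-3a,4,7,7a-tetrahydro-1,3-benzodioxol-6-yl]pent-2-enoate | CC(C)(C)OC(=O)/C=C/C(=O)CC1=CC(=O)[C@]2(C)OC(C)(C)O[C@@H]2C1=CN1CCCC1
F3 | step 12 | 7,8-O-dibutylstannylene acetal of tert-butyl (2E)-3-[(7R,8R)-7,8-dihydroxy-7-methyl-6-oxo-7,8-dihydro-6H-isochromen-3-yl]prop-2-enoate | CCCC[Sn]1(CCCC)O[C@@H]2C3=COC(/C=C/C(=O)OC(C)(C)C)=CC3=CC(=O)[C@]2(C)O1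
F4 | step 4 | (4R,5R)-5-ethenyl-N-methoxy-N,2,2,4-tetramethyl-1,3-dioxolane-4-carboxamide | CON(C)C(=O)[C@]1(C)OC(C)(C)O[C@@H]1C=C
F5 | step 4 | (4R,5R)-5-(2-hydroxyethyl)-N-methoxy-N,2,2,4-tetramethyl-1,3-dioxolane-4-carboxamide | CON(C)C(=O)[C@]1(C)OC(C)(C)O[C@@H]1CCO
F6 | step 4 | 1-[(4R,5R)-5-(2-hydroxyethyl)-2,2,4-trimethyl-1,3-dioxolan-4-yl]but-2-yn-1-one | CC#CC(=O)[C@]1(C)OC(C)(C)O[C@@H]1CCO
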